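**Overview**

- Retrosynthesis: the three CH2OH groups go back to three methyl esters and the ring A phenol to its triisopropylsilyl ether. Both furan C2-C3 bonds are then cut in one operation, leaving a linear bis(benzyl aryl ether) with two aryldiazoacetates, and the two ArO-CH2Ar bonds are cut last.
- Enabling feature: in each 2-aryl-3-hydroxymethyl-2,3-dihydrobenzofuran, C3 sits on the arene carbon ortho to the ring oxygen and C2 is the O-CH(aryl) carbon of that same oxygen. Each C2-C3 bond is therefore what a 1,5 C-H insertion of an aryl(ester)carbene into an ortho benzyloxy CH2 group makes, and the carbene ester becomes the CH2OH on C3.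
- Forward: one hub aldehyde from o-eugenol supplies rings B and C, and vanillin supplies ring A. Two Mitsunobu etherifications join A to B and then B to C, twofold diazo transfer follows, and both dihydrofuran rings are closed together by a chiral dirhodium catalyst.
- Stereochemistry: the catalyst fixes 2R at both C2 (cis esters form first), and methoxide epimerisation then places both C3 substituents trans to the C2 aryl groups. The E alkene comes from a stabilised Wittig ylide, and the final reduction and desilylation touch no stereocentre.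

Key step: step 13

Assumption: Rh2(S-PTTL)4 is taken to give 2R at the new O-CH(aryl) carbon, by analogy with one-ring ortho-benzyloxy aryldiazoacetates. This is to be confirmed on the one-ring diazo ester made from ether aldehyde 12, and Rh2(R-PTTL)4 replaces it, with nothing else changed, if the sense proves opposite.

Remark on descriptors: the cis esters are (2R,3S), the trans esters (2R,3R) and the trans alcohols (2R,3S). The S to R change in step 14 is a real inversion at C3. The R to S change in step 15 is only a change of CIP ranking, because CH2OH ranks below C2 whereas CO2Me ranks above it.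

**Route**

Step 1
Reactants: 1 2-allyl-6-methoxyphenol (o-eugenol)
Product: 2 2-allyl-6-methoxyphenyl acetate
Conditions: Ac2O, pyridine, cat. DMAP, 0 °C to rt
Reagents that add atoms: acetic anhydride, CC(=O)OC(C)=O
Why: DMAP-catalysed O-acylation of the phenol is routine, and the acetate lowers the electron density of the ring so that it should survive the ozonolysis and chlorite oxidation that follow.

Step 2
Reactants: 2 2-allyl-6-methoxyphenyl acetate
Product: 4 2-(2-acetoxy-3-methoxyphenyl)acetaldehyde, via ozonide 3 (not isolated)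
Conditions: O3, CH2Cl2, −78 °C; then PPh3, −78 °C to rt
Reagents that add atoms: ozone, [O-][O+]=O
Why: Ozonolysis with reductive work-up (Criegee mechanism) cleaves the terminal alkene far faster than ozone attacks the acylated arene at low temperature, and PPh3 reduces ozonide 3 to the arylacetaldehyde, which is carried on crude.

Step 3
Reactants: 4 2-(2-acetoxy-3-methoxyphenyl)acetaldehyde
Product: 5 2-(2-acetoxy-3-methoxyphenyl)acetic acid
Conditions: NaClO2, NaH2PO4, 2-methyl-2-butene, t-BuOH/H2O, 0 °C to rt
Reagents that add atoms: sodium chlorite, [Na+].[O-]Cl=O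
Why: The Pinnick (Lindgren) oxidation converts the enolisable aldehyde into the acid at buffered pH, where the aryl acetate is stable, and the alkene scavenger removes hypochlorous acid before it can chlorinate the arene.

Step 4
Reactants: 5 2-(2-acetoxy-3-methoxyphenyl)acetic acid
Product: 6 methyl 2-(2-hydroxy-3-methoxyphenyl)acetate
Conditions: MeOH, cat. H2SO4, reflux
Reagents that add atoms: methanol, CO
Why: Fischer esterification of the acid and acid-catalysed methanolysis of the aryl acetate run in the same flask, and the large excess of methanol should hold the product as the open hydroxy ester and not as the benzofuranone lactone.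

Step 5
Reactants: 6 methyl 2-(2-hydroxy-3-methoxyphenyl)acetate
Product: 8 methyl 2-(5-formyl-2-hydroxy-3-methoxyphenyl)acetate (hub aldehyde), via aldimine 7 (not isolated)
Conditions: hexamethylenetetramine, CF3CO2H, 80 °C; then H2O, rt
Reagents that add atoms: hexamethylenetetramine, C1N2CN3CN1CN(C2)C3; water, O
Why: In the Duff formylation the iminium electrophile can attack only para to the phenol because both ortho positions are substituted, and hydrolysis of aldimine 7 then frees the aldehyde.

Step 6
Reactants: 9 vanillin
Product: 10 3-methoxy-4-(triisopropylsilyloxy)benzaldehyde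
Conditions: i-Pr3SiCl, imidazole, DMF, rt
Reagents that add atoms: chlorotriisopropylsilane, CC(C)[Si](Cl)(C(C)C)C(C)C
Why: Imidazole-promoted silylation of the phenol gives a bulky aryl silyl ether that should withstand borohydride, Mitsunobu conditions, diazo transfer, the carbene step and brief methoxide treatment, and that comes off with fluoride at the end.

Step 7
Reactants: 10 3-methoxy-4-(triisopropylsilyloxy)benzaldehyde
Product: 11 [3-methoxy-4-(triisopropylsilyloxy)phenyl]methanol (ring A fragment)
Conditions: NaBH4, MeOH, 0 °C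
Reagents that add atoms: none
Why: Borohydride reduction of the aromatic aldehyde to the benzyl alcohol is fast at 0 °C and leaves the hindered aryl silyl ether intact.

Step 8
Reactants: 8 methyl 2-(5-formyl-2-hydroxy-3-methoxyphenyl)acetate; 11 [3-methoxy-4-(triisopropylsilyloxy)phenyl]methanol
Product: 12 methyl 2-[5-formyl-3-methoxy-2-[[3-methoxy-4-(triisopropylsilyloxy)phenyl]methoxy]phenyl]acetate (A-B ether aldehyde)
Conditions: PPh3, diisopropyl azodicarboxylate, THF, 0 °C to rt
Reagents that add atoms: none
Why: In this Mitsunobu etherification the para-formyl phenol is acidic enough to protonate the phosphine-azodicarboxylate adduct, and its phenoxide displaces the oxyphosphonium of the primary benzylic alcohol without base, so the arylacetate, aldehyde and silyl ether are spared.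

Step 9
Reactants: 12 A-B ether aldehyde
Product: 13 methyl 2-[5-(hydroxymethyl)-3-methoxy-2-[[3-methoxy-4-(triisopropylsilyloxy)phenyl]methoxy]phenyl]acetate (A-B ether benzyl alcohol)
Conditions: NaBH4, MeOH/THF, 0 °C
Reagents that add atoms: none
Why: Chemoselective borohydride reduction takes the aldehyde within minutes at 0 °C, whereas the methyl ester, the benzyl ether and the silyl ether do not react under these conditions.

Step 10
Reactants: 8 methyl 2-(5-formyl-2-hydroxy-3-methoxyphenyl)acetate; 14 methyl (triphenylphosphoranylidene)acetate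
Product: 15 methyl (E)-3-[4-hydroxy-3-methoxy-5-(2-methoxy-2-oxoethyl)phenyl]acrylate (ring C fragment)
Conditions: toluene, 80 °C
Reagents that add atoms: none
Why: Wittig olefination with a stabilised ylide is E-selective and is well known to tolerate free para-hydroxybenzaldehydes of the vanillin type.

Step 11
Reactants: 13 A-B ether benzyl alcohol; 15 ring C fragment
Product: 16 linear triester, methyl (E)-3-[3-methoxy-5-(2-methoxy-2-oxoethyl)-4-[[3-methoxy-5-(2-methoxy-2-oxoethyl)-4-[[3-methoxy-4-(triisopropylsilyloxy)phenyl]methoxy]phenyl]methoxy]phenyl]acrylate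
Conditions: PPh3, diisopropyl azodicarboxylate, THF, 0 °C to rt
Reagents that add atoms: none
Why: A second Mitsunobu etherification joins the ring C phenol to the primary benzylic alcohol of ring B under neutral conditions, so neither arylacetate CH2 group nor the cinnamate is disturbed.

Step 12
Reactants: 16 linear triester
Product: 17 bis(aryldiazoacetate), the analogue of 16 in which both ArCH2CO2Me groups have become ArC(=N2)CO2Me
Conditions: p-acetamidobenzenesulfonyl azide, DBU, MeCN, 0 °C to rt; product kept cold and dark and used at once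
Reagents that add atoms: p-acetamidobenzenesulfonyl azide, CC(=O)Nc1ccc(cc1)S(=O)(=O)N=[N+]=[N-]
Why: In this Regitz diazo transfer DBU deprotonates each arylacetate CH2 and the enolate takes N2 from the sulfonyl azide, the standard access to aryldiazoacetates, while the cinnamate has no acidic C-H and stays unchanged.

Step 13
Reactants: 17 bis(aryldiazoacetate)
Product: 20 cis,cis-bis(dihydrobenzofuran) triester (2R,3S in each furan ring), via ring B-closed monodiazo ester 18 (not isolated), via ring C-closed monodiazo ester 19 (not isolated)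
Conditions: Rh2(S-PTTL)4 = dirhodium tetrakis[N-phthaloyl-(S)-tert-leucinate] (2 mol%), toluene, −78 to −60 °C, slow addition of dilute 17
Reagents that add atoms: none
Why: Proposed new method: each diazo ester loses N2 on the dirhodium tetracarboxylate (divalent rhodium) to give a metal-bound donor-acceptor carbene, which inserts through a concerted, hydride-transfer-like three-centre transition state into one C-H bond of the neighbouring ArO-CH2-Ar group, so the two C2-C3 bonds form one after the other by way of 18 or 19. The closest known reaction type is the single enantioselective intramolecular 1,5 C-H insertion of ortho-benzyloxy aryldiazoacetates with chiral dirhodium carboxylates, which gives cis-2-aryl-2,3-dihydrobenzofuran-3-carboxylates; running it twice in one flask on a bis(diazo ester) is the untested part. Each of the two dihydrofuran rings (the one fused to ring B and the one fused to ring C) closes as a five-membered ring by 1,5 insertion, the carbene carbon becoming C3 and the ether CH2 carbon becoming C2. Both C2 centres (2R) are set by the chiral phthaloyl-tert-leucinate ligands, which select one of the two enantiotopic hydrogens of each O-CH2 group, and both C3 centres (3S, ester cis to the C2 aryl) are set relative to C2 by the compact insertion transition state. The step needs site, diastereo- and enantioselectivity at two places; the site is secured by the ortho placement of each carbene next to its own benzyloxy group, whose C-H bonds are activated by the ether oxygen and by a para-oxygenated arene, and the only alkene is an electron-poor trans-cinnamate that such carbenes cyclopropanate poorly. Since the two insertions are independent catalyst-controlled events in one molecule, a wrong-sense insertion should end in a separable diastereomer and leave the main product enriched in one enantiomer.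

Step 14
Reactants: 20 cis,cis-bis(dihydrobenzofuran) triester
Product: 21 trans,trans-bis(dihydrobenzofuran) triester (2R,3R in each furan ring)
Conditions: NaOMe (substoichiometric), MeOH/THF, 0 °C to rt, quenched with AcOH as soon as equilibrated
Reagents that add atoms: none
Why: Base epimerisation through the two ester enolates should move both C3 centres to the more stable trans arrangement, with methoxide matching the methyl esters, while C2 carries no acidic hydrogen and ring opening by beta-elimination would be the reverse of a 5-endo-trig closure and is therefore slow.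

Step 15
Reactants: 21 trans,trans-bis(dihydrobenzofuran) triester
Product: 22 silyl-protected triol, [(2R,3S)-5-[(2R,3S)-3-(hydroxymethyl)-5-[(E)-3-hydroxyprop-1-enyl]-7-methoxy-2,3-dihydro-1-benzofuran-2-yl]-7-methoxy-2-[3-methoxy-4-(triisopropylsilyloxy)phenyl]-2,3-dihydro-1-benzofuran-3-yl]methanol
Conditions: i-Bu2AlH (excess), CH2Cl2, −78 to −20 °C; aq. potassium sodium tartrate
Reagents that add atoms: none
Why: Hydride reduction with i-Bu2AlH takes the two saturated esters to primary alcohols and the cinnamate by 1,2-addition to the allylic alcohol, and no stereocentre is touched.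

Step 16
Reactants: 22 silyl-protected triol
Product: 23 target CNP0250921.1, 4-[(2R,3S)-3-(hydroxymethyl)-5-[(2R,3S)-3-(hydroxymethyl)-5-[(E)-3-hydroxyprop-1-enyl]-7-methoxy-2,3-dihydro-1-benzofuran-2-yl]-7-methoxy-2,3-dihydro-1-benzofuran-2-yl]-2-methoxyphenol
Conditions: Bu4NF, AcOH, THF, 0 °C
Reagents that add atoms: none
Why: Fluoride cleaves the aryl silyl ether, and the acetic acid buffer keeps the freed para-hydroxybenzylic ether from standing as a basic phenoxide, so the benzylic C2-O bond and the allylic alcohol should be left alone.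

**Compound list**

1 | 2-allyl-6-methoxyphenol (o-eugenol) | C=CCc1cccc(OC)c1O | starting material
2 | 2-allyl-6-methoxyphenyl acetate | C=CCc1cccc(OC)c1OC(C)=O | intermediate
3 | ozonide, 3-[(2-acetoxy-3-methoxyphenyl)methyl]-1,2,4-trioxolane | COc1cccc(CC2OCOO2)c1OC(C)=O | intermediate
4 | 2-(2-acetoxy-3-methoxyphenyl)acetaldehyde | O=CCc1cccc(OC)c1OC(C)=O | intermediate
5 | 2-(2-acetoxy-3-methoxyphenyl)acetic acid | OC(=O)Cc1cccc(OC)c1OC(C)=O | intermediate
6 | methyl 2-(2-hydroxy-3-methoxyphenyl)acetate | COC(=O)Cc1cccc(OC)c1O | intermediate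
7 | aldimine, methyl 2-[2-hydroxy-5-(iminomethyl)-3-methoxyphenyl]acetate (drawn in its simplest N-H form; an N-substituted iminium salt in the acid) | COC(=O)Cc1cc(C=N)cc(OC)c1O | intermediate
8 | hub aldehyde, methyl 2-(5-formyl-2-hydroxy-3-methoxyphenyl)acetate | COC(=O)Cc1cc(C=O)cc(OC)c1O | intermediate
9 | vanillin | COc1cc(C=O)ccc1O | starting material
10 | 3-methoxy-4-(triisopropylsilyloxy)benzaldehyde | COc1cc(C=O)ccc1O[Si](C(C)C)(C(C)C)C(C)C | intermediate
11 | [3-methoxy-4-(triisopropylsilyloxy)phenyl]methanol | COc1cc(CO)ccc1O[Si](C(C)C)(C(C)C)C(C)C | intermediate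
12 | A-B ether aldehyde, methyl 2-[5-formyl-3-methoxy-2-[[3-methoxy-4-(triisopropylsilyloxy)phenyl]methoxy]phenyl]acetate | COC(=O)Cc1cc(C=O)cc(OC)c1OCc1ccc(O[Si](C(C)C)(C(C)C)C(C)C)c(OC)c1 | intermediate
13 | A-B ether benzyl alcohol, methyl 2-[5-(hydroxymethyl)-3-methoxy-2-[[3-methoxy-4-(triisopropylsilyloxy)phenyl]methoxy]phenyl]acetate | COC(=O)Cc1cc(CO)cc(OC)c1OCc1ccc(O[Si](C(C)C)(C(C)C)C(C)C)c(OC)c1 | intermediate
14 | methyl (triphenylphosphoranylidene)acetate | COC(=O)C=P(c1ccccc1)(c1ccccc1)c1ccccc1 | starting material
15 | ring C fragment, methyl (E)-3-[4-hydroxy-3-methoxy-5-(2-methoxy-2-oxoethyl)phenyl]acrylate | COC(=O)Cc1cc(/C=C/C(=O)OC)cc(OC)c1O | intermediate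
16 | linear triester with rings A, B and C joined by two ArO-CH2Ar links | COC(=O)Cc1cc(/C=C/C(=O)OC)cc(OC)c1OCc1cc(CC(=O)OC)c(OCc2ccc(O[Si](C(C)C)(C(C)C)C(C)C)c(OC)c2)c(OC)c1 | intermediate
17 | bis(aryldiazoacetate), 16 with a diazo group on each arylacetate carbon | COC(=O)C(=[N+]=[N-])c1cc(/C=C/C(=O)OC)cc(OC)c1OCc1cc(C(=[N+]=[N-])C(=O)OC)c(OCc2ccc(O[Si](C(C)C)(C(C)C)C(C)C)c(OC)c2)c(OC)c1 | intermediate
18 | ring B-closed monodiazo ester, methyl (2R,3S)-5-[[2-(1-diazo-2-methoxy-2-oxoethyl)-6-methoxy-4-[(E)-3-methoxy-3-oxoprop-1-enyl]phenoxy]methyl]-7-methoxy-2-[3-methoxy-4-(triisopropylsilyloxy)phenyl]-2,3-dihydro-1-benzofuran-3-carboxylate | COc1cc([C@@H]2Oc3c(OC)cc(COc4c(OC)cc(/C=C/C(=O)OC)cc4C(=[N+]=[N-])C(=O)OC)cc3[C@@H]2C(=O)OC)ccc1O[Si](C(C)C)(C(C)C)C(C)C | intermediate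
19 | ring C-closed monodiazo ester, methyl (2R,3S)-2-[3-(1-diazo-2-methoxy-2-oxoethyl)-5-methoxy-4-[[3-methoxy-4-(triisopropylsilyloxy)phenyl]methoxy]phenyl]-7-methoxy-5-[(E)-3-methoxy-3-oxoprop-1-enyl]-2,3-dihydro-1-benzofuran-3-carboxylate | COc1cc(COc3c(OC)cc([C@@H]4Oc5c(OC)cc(/C=C/C(=O)OC)cc5[C@@H]4C(=O)OC)cc3C(=[N+]=[N-])C(=O)OC)ccc1O[Si](C(C)C)(C(C)C)C(C)C | intermediate
20 | cis,cis triester, methyl (2R,3S)-5-[(2R,3S)-7-methoxy-3-(methoxycarbonyl)-5-[(E)-3-methoxy-3-oxoprop-1-enyl]-2,3-dihydro-1-benzofuran-2-yl]-7-methoxy-2-[3-methoxy-4-(triisopropylsilyloxy)phenyl]-2,3-dihydro-1-benzofuran-3-carboxylate | COc1cc([C@@H]2Oc3c(OC)cc([C@@H]4Oc5c(OC)cc(/C=C/C(=O)OC)cc5[C@@H]4C(=O)OC)cc3[C@@H]2C(=O)OC)ccc1O[Si](C(C)C)(C(C)C)C(C)C | intermediate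
21 | trans,trans triester, the (2R,3R),(2R,3R) epimer of 20 | COc1cc([C@@H]2Oc3c(OC)cc([C@@H]4Oc5c(OC)cc(/C=C/C(=O)OC)cc5[C@H]4C(=O)OC)cc3[C@H]2C(=O)OC)ccc1O[Si](C(C)C)(C(C)C)C(C)C | intermediate
22 | silyl-protected triol, (2R,3S) in each furan ring, E allylic alcohol | COc1cc([C@@H]2Oc3c(OC)cc([C@@H]4Oc5c(OC)cc(/C=C/CO)cc5[C@H]4CO)cc3[C@H]2CO)ccc1O[Si](C(C)C)(C(C)C)C(C)C | intermediate
23 | CNP0250921.1, 4-[(2R,3S)-3-(hydroxymethyl)-5-[(2R,3S)-3-(hydroxymethyl)-5-[(E)-3-hydroxyprop-1-enyl]-7-methoxy-2,3-dihydro-1-benzofuran-2-yl]-7-methoxy-2,3-dihydro-1-benzofuran-2-yl]-2-methoxyphenol | COc1cc([C@@H]2Oc3c(OC)cc([C@@H]4Oc5c(OC)cc(/C=C/CO)cc5[C@H]4CO)cc3[C@H]2CO)ccc1O | target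

**Step count and risks**

Total step count: 16. Longest linear sequence: 13 steps (steps 1 to 5, 8, 9 and 11 to 16, from o-eugenol).

Steps most likely to fail:

1. Step 13 (proposed new method). Once the first ring has closed, the second carbene may be diverted into carbene dimerisation, reaction with adventitious water or reaction with the cinnamate. The two insertions may also run with unequal facial selectivity and give a mixture of diastereomers that is hard to separate. The fallback closes the rings one at a time, using only the known single insertion; it sets out from 12 and comes back at 21.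
   - Diazo transfer to 12 (p-acetamidobenzenesulfonyl azide, DBU, MeCN) would give the one-ring diazo ester aldehyde F1.
   - Rh2(S-PTTL)4 in toluene at −78 °C would close the ring B furan to the cis dihydrobenzofuran aldehyde F2, which also serves to assign the sense of induction.
   - Brief NaOMe in MeOH would give the trans ester aldehyde F3, and NaBH4 in MeOH at 0 °C the trans benzyl alcohol F4.
   - Mitsunobu coupling of F4 with 15 would give the A-B-C ether F5, and a second diazo transfer the monodiazo ester F6.
   - A second single insertion with the same catalyst would give the triester F7, with ring B trans and ring C cis, and NaOMe in MeOH would epimerise the remaining cis centre to give 21.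

2. Step 14. Methoxide may strip the aryl silyl ether, after which the free para-phenoxide can open the adjacent C2-O bond through a quinone methide and erode C2, or the equilibration may stall before both centres have turned over. The fallback moves the equilibration to the aldehyde oxidation level, where a mild amine base suffices; it sets out from 20 and comes back at 22.
   - i-Bu2AlH reduction of 20 would give the cis,cis silyl triol F8.
   - Dess-Martin periodinane with NaHCO3 in CH2Cl2 would oxidise all three alcohols to the cis,cis trialdehyde F9.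
   - Et3N in CH2Cl2 would equilibrate the two alpha-aryl aldehydes to the trans,trans trialdehyde F10.
   - Luche reduction (NaBH4, CeCl3·7H2O, MeOH, −40 °C) would return all three aldehydes to alcohols and give 22.

3. Step 5. In hot CF3CO2H the ortho-hydroxy ester may lactonise to the benzofuranone faster than the ring is formylated, which removes the activating phenol and stops the reaction. The fallback installs the para carbon by halogenation and palladium coupling and bypasses 8 and 12; it sets out from 6 and comes back at 15 (ring C branch) and at 13 (ring B branch).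
   - N-bromosuccinimide in MeCN at 0 °C would brominate the only free position para to the phenol and give the bromophenol F11.
   - Heck reaction of F11 with methyl acrylate (Pd(OAc)2, P(o-tol)3, Et3N, DMF, 100 °C) would give 15 directly.
   - Mitsunobu etherification of F11 with 11 would give the A-B ether aryl bromide F12.
   - Stille coupling of F12 with (tributylstannyl)methanol (Pd(PPh3)4, dioxane, 100 °C) would give 13.

**Further compounds**

F1 | step 13 | one-ring diazo ester aldehyde, methyl 2-diazo-2-[5-formyl-3-methoxy-2-[[3-methoxy-4-(triisopropylsilyloxy)phenyl]methoxy]phenyl]acetate | COC(=O)C(=[N+]=[N-])c1cc(C=O)cc(OC)c1OCc1ccc(O[Si](C(C)C)(C(C)C)C(C)C)c(OC)c1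
F2 | step 13 | cis dihydrobenzofuran aldehyde, methyl (2R,3S)-5-formyl-7-methoxy-2-[3-methoxy-4-(triisopropylsilyloxy)phenyl]-2,3-dihydro-1-benzofuran-3-carboxylate | COc1cc([C@@H]2Oc3c(OC)cc(C=O)cc3[C@@H]2C(=O)OC)ccc1O[Si](C(C)C)(C(C)C)C(C)C
F3 | step 13 | trans ester aldehyde, the (2R,3R) epimer of F2 | COc1cc([C@@H]2Oc3c(OC)cc(C=O)cc3[C@H]2C(=O)OC)ccc1O[Si](C(C)C)(C(C)C)C(C)C
F4 | step 13 | trans benzyl alcohol, methyl (2R,3R)-5-(hydroxymethyl)-7-methoxy-2-[3-methoxy-4-(triisopropylsilyloxy)phenyl]-2,3-dihydro-1-benzofuran-3-carboxylate | COc1cc([C@@H]2Oc3c(OC)cc(CO)cc3[C@H]2C(=O)OC)ccc1O[Si](C(C)C)(C(C)C)C(C)C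
F5 | step 13 | A-B-C ether, F4 O-alkylating the phenol of 15 | COc1cc([C@@H]2Oc3c(OC)cc(COc4c(OC)cc(/C=C/C(=O)OC)cc4CC(=O)OC)cc3[C@H]2C(=O)OC)ccc1O[Si](C(C)C)(C(C)C)C(C)C
F6 | step 13 | monodiazo ester, F5 with a diazo group on the ring C arylacetate carbon | COc1cc([C@@H]2Oc3c(OC)cc(COc4c(OC)cc(/C=C/C(=O)OC)cc4C(=[N+]=[N-])C(=O)OC)cc3[C@H]2C(=O)OC)ccc1O[Si](C(C)C)(C(C)C)C(C)C
F7 | step 13 | triester with ring B furan trans (2R,3R) and ring C furan cis (2R,3S) | COc1cc([C@@H]2Oc3c(OC)cc([C@@H]4Oc5c(OC)cc(/C=C/C(=O)OC)cc5[C@@H]4C(=O)OC)cc3[C@H]2C(=O)OC)ccc1O[Si](C(C)C)(C(C)C)C(C)C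
F8 | step 14 | cis,cis silyl triol, (2R,3R) in each furan ring | COc1cc([C@@H]2Oc3c(OC)cc([C@@H]4Oc5c(OC)cc(/C=C/CO)cc5[C@@H]4CO)cc3[C@@H]2CO)ccc1O[Si](C(C)C)(C(C)C)C(C)C
F9 | step 14 | cis,cis trialdehyde, (2R,3S) in each furan ring, E enal | COc1cc([C@@H]2Oc3c(OC)cc([C@@H]4Oc5c(OC)cc(/C=C/C=O)cc5[C@@H]4C=O)cc3[C@@H]2C=O)ccc1O[Si](C(C)C)(C(C)C)C(C)C
F10 | step 14 | trans,trans trialdehyde, (2R,3R) in each furan ring, E enal | COc1cc([C@@H]2Oc3c(OC)cc([C@@H]4Oc5c(OC)cc(/C=C/C=O)cc5[C@H]4C=O)cc3[C@H]2C=O)ccc1O[Si](C(C)C)(C(C)C)C(C)C
F11 | step 5 | bromophenol, methyl 2-(5-bromo-2-hydroxy-3-methoxyphenyl)acetate | COC(=O)Cc1cc(Br)cc(OC)c1O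
F12 | step 5 | A-B ether aryl bromide, methyl 2-[5-bromo-3-methoxy-2-[[3-methoxy-4-(triisopropylsilyloxy)phenyl]methoxy]phenyl]acetate | COC(=O)Cc1cc(Br)cc(OC)c1OCc1ccc(O[Si](C(C)C)(C(C)C)C(C)C)c(OC)c1
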